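(The rate constants stand for no real mixture, and the outcome is calculated.)

To choose a flask for triple product one must first reckon how far along its chain a flask stands, and that question can be separated from time.

| setting | teal | violet | green | grey | amber | blue |
|---|---|---|---|---|---|---|
| starting material | 19 mM (in portions, 3, over 2.0 min) | 19 mM | 19 mM | 19 mM (fed, over 2.0 min) | 19 mM (fed, over 2.0 min) | 19 mM (fed, over 30 s) |
| coupling partner | 76.0 mM | 76.0 mM | 76.0 mM (fed, over 2.0 min) | 76.0 mM | 76.0 mM | 76.0 mM |
| temperature | 25 °C |  | 25 °C | 25 °C |  | 25 °C |
| time | 2.5 min | 2.5 min | 2.5 min | 2.5 min | 2.5 min | 2.5 min |
| remark | first portion at the start, last at 2.0 min | everything together at the start at −5 °C, warmed to 25 °C at 2.0 min | all else is in the flask from the start; the feed brings no volume worth counting | all else is in the flask from the start; the feed brings no volume worth counting | the addition at −5 °C, then warmed to 25 °C; the feed brings no volume worth counting | all else is in the flask from the start; the feed brings no volume worth counting |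

* the flask that comes out highest in amount of triple product, in percent of the starting material charged, or "all alike" when all lie within 1.5 percentage points (teal / violet / green / grey / amber / blue / all alike)
* triple product at the end, in percent of the starting material charged, teal
* triple product at the end, in percent of the starting material charged, violet
* triple product at the end, in percent of the starting material charged, green
* triple product at the end, in percent of the starting material charged, grey
* triple product at the end, in percent of the starting material charged, amber
* triple product at the end, in percent of the starting material charged, blue

    coupling partner → decomposition product (k1 = 6.0 × 10⁻⁵ s⁻¹, Ea1 = 102 kJ mol⁻¹)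
    coupling partner + mono adduct → double product + by-product (k2 = 0.51 M⁻¹ s⁻¹, Ea2 = 36.0 kJ mol⁻¹)
    starting material + coupling partner → mono adduct + by-product (k3 = 0.19 M⁻¹ s⁻¹, Ea3 = 46.0 kJ mol⁻¹)
    coupling partner + double product → triple product + by-product (k4 = 0.38 M⁻¹ s⁻¹, Ea4 = 37.0 kJ mol⁻¹)
    (constants at 25 °C)

- the list of constants is for 25 °C, to be carried to other temperatures by the activation energies

Each coupling has the coupling partner's concentration B in its rate, so dividing one coupling rate by another removes both B and time. Mono adduct is consumed 2.68 times as fast per molecule as starting material, and this relay ratio, a selectivity factor, has a companion for the last coupling, 2.00.

Let x be the fraction of starting material left. Mono adduct is then the difference of x and x raised to the relay ratio, over the ratio less one. Double product follows by the same chain solution one rung on, and triple product is the balance. This map holds whatever B does, for a charge present from the start at one temperature.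

Along the map, triple product leaves with zero slope, since it needs double product, which needs mono adduct; its slope then follows double product. It runs towards a level of 100 percent, because the partner charge is 4.00 per starting material against the 3 needed.

Blue is the flask reckoned here: its starting material stays 2.25 min on average, longer than grey's or teal's, while green's stays longer but meets a coupling partner that is fed over 2.0 min. Blue's 30 s feed is not a charge present from the start, so the map serves for blue as an estimate. Violet and amber are left unreckoned; both stand at −5 °C for 2.0 min, and the activation energies of the couplings differ, 46.0 kJ mol⁻¹ for the first against 36.0 kJ mol⁻¹ for the second. At full partner charge blue's clock, the first-step constant times B times the stay, reads 1.95, and x is that clock's negative exponential. The partner's own decay is far slower than this first step.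

| Point on the map | x | mono adduct | double product | triple product |
|---|---|---|---|---|
| mono adduct peak | 55.6% | 20.7% | 15.5% | 8.12% |
| blue, first pass | 14.2% | 8.14% | 16.0% | 61.6% |
| blue, second pass | 24.6% | 13.2% | 20.9% | 41.2% |

The first pass would leave 33.2 mM of partner, so the second pass uses the mean of that and the charge. Triple product lies below double product at the mono adduct peak and above it at the second pass. The hand figure for blue is 41.2%.

The forecast named blue, with teal 28%, violet 9%, green 25%, grey 29%, amber 6% and blue 42%, on the ground of “how much warm contact time with the partner”.

The simulation gives teal 28.4%, violet 9.05%, green 25.4%, grey 27.2%, amber 6.03% and blue 42.7%, blue being highest. Blue keeps 23.9% of its starting material at 2.50 min, and the relay ratios turn that reading into 42.5% of triple product.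

The neighbour of blue with 19 mM of coupling partner keeps 69.2% of its starting material, and the same ratios give 2.69% of triple product. The computed flask holds 2.72%.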